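**Retrosynthetic overview**
1. 29 ⇒ 21 + 26. The last C–C bond is the C3 aroylation of the fully alkylated bicyclic vinylogous ester, and one hydrolysis then frees the enol and the phenol.
2. 21 ⇒ 17 + 19. C7 and the endo geranyl chain come from exo-face hydroboration of a 7-methylidene group followed by B-alkyl Suzuki coupling.
3. 17 ⇒ 14. The bicyclo[3.3.1] core comes from an oxidative ring expansion in which C8 shifts from C9 to C1 in the cis-hydrindane aldol 15. This forms the C1–C8 bond between two quaternary carbons.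
4. 14 ⇒ 12 + 13 ⇒ 10 + 7. C5 is set by enantioselective phase-transfer prenylation of a 2-acylcyclopentanone, and alkyne 3 feeds both 7 and 19.
5. Ring order: cyclopentane (bought in 8), then cyclohexenone ring A (aldol), then expansion of the cyclopentane to cyclohexanone ring B.

Atom labels: C1 is the bridgehead next to CMe2 (C8). C2–C4 are the enolised β-diketone carbons. C5 is the other bridgehead, C6 the CH2, C7 the CH bearing geranyl, and C9 the bridging ketone.

Assumption: the catalyst antipode that gives (5S)-14 is fixed by a small test run ((S,S) is written), and the target is treated as one of its rapidly interconverting enol tautomers.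

**Step 1**
Reactants: 1 5-bromo-2-methylpent-2-ene; 2 lithium acetylide–ethylenediamine complex
Product: 3 6-methylhept-5-en-1-yne
Conditions: DMSO, 10 °C → rt
Reagents that add atoms: none
Why: Acetylide alkylation (SN2) of an unhindered primary bromide in a dipolar aprotic solvent; the trisubstituted alkene is inert and no stereocentre is formed.

**Step 2**
Reactants: 3 6-methylhept-5-en-1-yne
Product: 5 methyl 7-methyloct-6-en-2-ynoate, via lithium alkynide 4 (not isolated)
Conditions: n-BuLi, THF, −78 °C; ClCO2Me, −78 → 0 °C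
Reagents that add atoms: methyl chloroformate, COC(=O)Cl; n-butyllithium, [Li]CCCC (Li of 4 only)
Why: Deprotonation of the terminal alkyne and C-acylation of the alkynide with a chloroformate (alkynoate synthesis) stops at the ester, because the ynoate is a much poorer acylating agent than the chloroformate.

**Step 3**
Reactants: 5 methyl 7-methyloct-6-en-2-ynoate
Product: 7 (2E)-3-methoxy-7-methylocta-2,6-dienoic acid, via methoxy-dienoate ester 6 (not isolated)
Conditions: NaOMe (0.2 equiv), MeOH, 65 °C; then KOH, H2O, 65 °C; cold 1 M HCl to pH 3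
Reagents that add atoms: methanol, CO; potassium hydroxide, [K+].[OH-]
Why: Base-catalysed oxa-Michael addition of methanol to the ynoate equilibrates to the more stable (E)-β-methoxy enoate (alkyl chain cis to the carbonyl), and in-flask saponification gives the acid, whose vinylogous-carbonate unit survives brief cold acidification.

**Step 4**
Reactants: 8 2-methylcyclopentane-1,3-dione
Product: 9 2,2-dimethylcyclopentane-1,3-dione
Conditions: MeI, KOH, H2O–dioxane, reflux
Reagents that add atoms: iodomethane, CI
Why: C-alkylation of the stabilised cyclic 1,3-diketone enolate with MeI gives the achiral gem-dimethyl dione (the future C8).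

**Step 5**
Reactants: 9 2,2-dimethylcyclopentane-1,3-dione
Product: 10 2,2-dimethyl-3-methylidenecyclopentan-1-one
Conditions: Ph3PCH3Br (1.0 equiv), KOt-Bu, THF, 0 °C (ylide preformed); then 9, 0 °C → rt
Reagents that add atoms: methyltriphenylphosphonium bromide, C[P+](c1ccccc1)(c1ccccc1)c1ccccc1.[Br-]
Why: Wittig methylenation with one equivalent of non-stabilised ylide converts one of the two homotopic ketones, and the remaining ketone is less electrophilic than the dione, so the bis-olefin stays minor; the new CH2 becomes C1' of the geranyl chain.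

**Step 6**
Reactants: 7 (2E)-3-methoxy-7-methylocta-2,6-dienoic acid; 10 2,2-dimethyl-3-methylidenecyclopentan-1-one
Product: 12 5-[(2E)-3-methoxy-7-methylocta-2,6-dienoyl]-2,2-dimethyl-3-methylidenecyclopentan-1-one (keto–enol mixture), via acid chloride 11 (not isolated)
Conditions: 7, (COCl)2, cat. DMF, CH2Cl2, 0 °C, evaporate; then 10, MgBr2·OEt2, i-Pr2NEt, CH2Cl2, rt
Reagents that add atoms: oxalyl chloride, O=C(Cl)C(=O)Cl (Cl of 11 only)
Why: Soft-enolisation crossed-Claisen C-acylation: 10 can enolise only toward C5 because the other α-carbon is quaternary, and the product is removed as its Mg diketonate chelate, which suppresses O- and di-acylation and holds the enol oxygen away from the β-methoxy-enone carbon (no pyranone closure).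

**Step 7**
Reactants: 12 5-[(2E)-3-methoxy-7-methylocta-2,6-dienoyl]-2,2-dimethyl-3-methylidenecyclopentan-1-one; 13 1-bromo-3-methylbut-2-ene (prenyl bromide)
Product: 14 (5S)-5-[(2E)-3-methoxy-7-methylocta-2,6-dienoyl]-2,2-dimethyl-3-methylidene-5-(3-methylbut-2-enyl)cyclopentan-1-one
Conditions: (S,S)-3,4,5-trifluorophenyl-NAS bromide (Maruoka catalyst, 2 mol %), Cs2CO3, toluene, −20 °C
Reagents that add atoms: none
Why: Asymmetric phase-transfer alkylation (Maruoka type, established for cyclic β-keto esters and α-acyl lactones): carbonate removes the acidic C5–H, the planar diketonate sits as a tight ion pair in the chiral pocket of the N-spiro binaphthyl ammonium ion, and soft prenyl bromide attacks one face in an SN2 C-alkylation, which sets the quaternary centre C5 as (S), the only stereocentre set by an external chiral source.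

**Step 8**
Reactants: 14 (5S)-quaternary diketone
Product: 17 (1R,5S)-2-methoxy-8,8-dimethyl-7-methylidene-1,5-bis(3-methylbut-2-enyl)bicyclo[3.3.1]non-2-ene-4,9-dione, via hydrindane aldol 15 (not isolated), via iodonium zwitterion 16 (not isolated)
Conditions: LDA (1.1 equiv), THF, −78 → 0 °C; then MeOH, KOH, PhI(OAc)2 (1.2 equiv), 0 °C → rt
Reagents that add atoms: (diacetoxyiodo)benzene, CC(=O)OI(OC(C)=O)c1ccccc1 (PhI unit of 16 only; nothing stays in 17)
Why: Proposed new method: one-flask vinylogous aldol / iodine(III) oxidation / vinylogous semipinacol 1,2-shift onto a fully substituted terminus; LDA removes the only acidic proton of 14 (γ-CH2, C1), the dienolate adds to the C9 ketone from the face that carries its own tether (cis-hydrindane 15, so C9 follows C5), KOH/MeOH then exchanges the remaining C1–H, the extended enolate takes up PhI(III) at its unhindered α-carbon C3 to give 16, and departure of PhI from this 2-methoxyallyl system develops charge at tertiary C1, to which the aligned, electron-rich allylic quaternary carbon C8 migrates while the C9 alkoxide collapses to the ketone (C5 carries an acyl group and migrates poorly), so the cyclopentane becomes the cyclohexanone, the C1–C8 bond between two quaternary carbons is formed, and C1 can only arise as (R) because the C2–C4 bridge ties it to C5; isolated alkenes are inert to PhI(OAc)2 in basic methanol; closest known reaction type: hypervalent-iodine oxidative ring expansion (semipinacol) of hydroxy-hydrindenone vinylogous esters that have a CH2 migration terminus, and halohydrin-type semipinacol ring enlargement.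

**Step 9**
Reactants: 3 6-methylhept-5-en-1-yne
Product: 19 (1E)-1-iodo-2,6-dimethylhepta-1,5-diene, via vinylalane 18 (not isolated)
Conditions: Me3Al, Cp2ZrCl2 (25 mol %), CH2Cl2, 0 °C → rt; I2, THF, −30 °C
Reagents that add atoms: trimethylaluminium, C[Al](C)C; iodine, II
Why: Negishi Zr-catalysed methylalumination is a syn carbometallation that places Al on the terminal carbon, and iodinolysis proceeds with retention, so only the E-trisubstituted vinyl iodide forms while the isolated trisubstituted alkene is untouched.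

**Step 10**
Reactants: 17 7-methylidene bicyclic vinylogous ester; 19 (1E)-1-iodo-2,6-dimethylhepta-1,5-diene
Product: 21 (1R,5S,7S)-7-[(2E)-3,7-dimethylocta-2,6-dienyl]-2-methoxy-8,8-dimethyl-1,5-bis(3-methylbut-2-enyl)bicyclo[3.3.1]non-2-ene-4,9-dione, via B-alkyl-9-BBN adduct 20 (not isolated)
Conditions: 9-BBN, THF, 0 °C → rt; then aq. Cs2CO3, 19, PdCl2(dppf) (5 mol %), AsPh3, DMF, rt → 45 °C
Reagents that add atoms: 9-borabicyclo[3.3.1]nonane, C1CC2CCCC(C1)B2 (boryl group of 20 only; only its H stays in 21)
Why: Hydroboration / B-alkyl Suzuki–Miyaura coupling: 9-BBN selects the 1,1-disubstituted alkene over the trisubstituted prenyl alkenes and the hindered or vinylogous carbonyls, and it approaches from the open exo face because the endo face is roofed by the C2–C4 bridge, so H ends exo and CH2B endo (C7 = S, ring B relaxing to a boat), and the Pd coupling joins CH2 to the vinyl iodide with retention of the E geometry.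

**Step 11**
Reactants: 22 3-bromophenol
Product: 23 (3-bromophenoxy)(tert-butyl)dimethylsilane
Conditions: TBSCl, imidazole, DMF, rt
Reagents that add atoms: tert-butyldimethylsilyl chloride, CC(C)(C)[Si](C)(C)Cl
Why: Standard imidazole-promoted silylation masks the phenol for the organolithium steps.

**Step 12**
Reactants: 23 (3-bromophenoxy)(tert-butyl)dimethylsilane
Product: 26 3-[(tert-butyldimethylsilyl)oxy]benzoyl chloride, via aryllithium 24 (not isolated), via lithium carboxylate 25 (not isolated)
Conditions: n-BuLi, THF, −78 °C; CO2; evaporate; (COCl)2, cat. DMF, CH2Cl2, 0 °C → rt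
Reagents that add atoms: carbon dioxide, O=C=O; oxalyl chloride, O=C(Cl)C(=O)Cl; n-butyllithium, [Li]CCCC (Li of 24 and 25 only)
Why: Bromine–lithium exchange, carboxylation and chlorination of the lithium carboxylate with oxalyl chloride; the salt gives LiCl instead of HCl, so the aryl silyl ether survives, and a meta-lithio aryl silyl ether cannot undergo silyl migration.

**Step 13**
Reactants: 21 7-geranyl bicyclic vinylogous ester; 26 3-[(tert-butyldimethylsilyl)oxy]benzoyl chloride
Product: 28 (1R,5R,7S)-3-{3-[(tert-butyldimethylsilyl)oxy]benzoyl}-7-[(2E)-3,7-dimethylocta-2,6-dienyl]-2-methoxy-8,8-dimethyl-1,5-bis(3-methylbut-2-enyl)bicyclo[3.3.1]non-2-ene-4,9-dione, via C3-lithio species 27 (not isolated)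
Conditions: LiTMP, THF, −78 °C; then 26, −78 → 0 °C
Reagents that add atoms: lithium 2,2,6,6-tetramethylpiperidide, [Li]N1C(C)(C)CCCC1(C)C (Li of 27 only)
Why: Directed vinylic lithiation of the β-methoxy enone at C3 followed by acylation with an aroyl chloride, the established way to 3-acylate this ring system once both bridgeheads are quaternary; C3–H is the only acidic C–H left and no stereocentre is touched.

**Step 14**
Reactants: 28 3-aroyl vinylogous ester
Product: 29 (1S,5S,7S)-7-[(2E)-3,7-dimethylocta-2,6-dienyl]-4-hydroxy-3-(3-hydroxybenzoyl)-8,8-dimethyl-1,5-bis(3-methylbut-2-enyl)bicyclo[3.3.1]non-3-ene-2,9-dione (target)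
Conditions: LiOH, dioxane–H2O, 90 °C; then 1 M HCl
Reagents that add atoms: lithium hydroxide, [Li+].[OH-]
Why: Hydroxide addition–elimination at C2 of the doubly activated vinylogous ester and simultaneous cleavage of the phenolic silyl ether give the enolised triketone in one operation; C1 and C5 are quaternary and C7 is not enolisable, so nothing epimerises.

**Compound list**
1 | 5-bromo-2-methylpent-2-ene | CC(C)=CCCBr | starting material
2 | lithium acetylide–ethylenediamine complex | [Li]C#C.NCCN | starting material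
3 | 6-methylhept-5-en-1-yne | C#CCCC=C(C)C | intermediate
4 | (6-methylhept-5-en-1-ynyl)lithium (not isolated) | [Li]C#CCCC=C(C)C | intermediate
5 | methyl 7-methyloct-6-en-2-ynoate | COC(=O)C#CCCC=C(C)C | intermediate
6 | methyl (2E)-3-methoxy-7-methylocta-2,6-dienoate (not isolated) | COC(=O)/C=C(\CCC=C(C)C)OC | intermediate
7 | (2E)-3-methoxy-7-methylocta-2,6-dienoic acid | OC(=O)/C=C(\CCC=C(C)C)OC | intermediate
8 | 2-methylcyclopentane-1,3-dione | CC1C(=O)CCC1=O | starting material
9 | 2,2-dimethylcyclopentane-1,3-dione | CC1(C)C(=O)CCC1=O | intermediate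
10 | 2,2-dimethyl-3-methylidenecyclopentan-1-one | C=C1CCC(=O)C1(C)C | intermediate
11 | (2E)-3-methoxy-7-methylocta-2,6-dienoyl chloride (not isolated) | ClC(=O)/C=C(\CCC=C(C)C)OC | intermediate
12 | 5-[(2E)-3-methoxy-7-methylocta-2,6-dienoyl]-2,2-dimethyl-3-methylidenecyclopentan-1-one (C5 labile, keto–enol mixture) | C=C1CC(C(=O)/C=C(\CCC=C(C)C)OC)C(=O)C1(C)C | intermediate
13 | 1-bromo-3-methylbut-2-ene (prenyl bromide) | CC(C)=CCBr | starting material
14 | (5S)-5-[(2E)-3-methoxy-7-methylocta-2,6-dienoyl]-2,2-dimethyl-3-methylidene-5-(3-methylbut-2-enyl)cyclopentan-1-one | C=C1C[C@@](CC=C(C)C)(C(=O)/C=C(\CCC=C(C)C)OC)C(=O)C1(C)C | intermediate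
15 | (3aR,7aR)-7a-hydroxy-6-methoxy-1,1-dimethyl-2-methylidene-3a,7-bis(3-methylbut-2-enyl)-1,2,3,3a,7,7a-hexahydro-4H-inden-4-one, cis-fused, C7 epimers (not isolated) | C=C1C[C@@]2(CC=C(C)C)C(=O)C=C(OC)C(CC=C(C)C)[C@@]2(O)C1(C)C | intermediate
16 | (3aR,7aS)-6-methoxy-1,1-dimethyl-2-methylidene-3a,7-bis(3-methylbut-2-enyl)-4-oxo-5-(phenyliodonio)-1,2,3,3a,4,5-hexahydro-7aH-inden-7a-olate, same ring-fusion geometry as 15 (not isolated) | C=C1C[C@@]2(CC=C(C)C)C(=O)C([I+]c3ccccc3)C(OC)=C(CC=C(C)C)[C@@]2([O-])C1(C)C | intermediate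
17 | (1R,5S)-2-methoxy-8,8-dimethyl-7-methylidene-1,5-bis(3-methylbut-2-enyl)bicyclo[3.3.1]non-2-ene-4,9-dione | C=C1C[C@]2(CC=C(C)C)C(=O)[C@@](CC=C(C)C)(C(OC)=CC2=O)C1(C)C | intermediate
18 | [(1E)-2,6-dimethylhepta-1,5-dienyl]dimethylalane (not isolated) | CC(C)=CCC/C(C)=C/[Al](C)C | intermediate
19 | (1E)-1-iodo-2,6-dimethylhepta-1,5-diene | CC(C)=CCC/C(C)=C/I | intermediate
20 | 9-{[(1R,5S,7S)-bicyclic core-7-yl]methyl}-9-BBN, CH2B endo (not isolated) | C1CC2CCCC(C1)B2C[C@H]3C[C@]4(CC=C(C)C)C(=O)[C@@](CC=C(C)C)(C(OC)=CC4=O)C3(C)C | intermediate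
21 | (1R,5S,7S)-7-[(2E)-3,7-dimethylocta-2,6-dienyl]-2-methoxy-8,8-dimethyl-1,5-bis(3-methylbut-2-enyl)bicyclo[3.3.1]non-2-ene-4,9-dione | CC(C)=CCC/C(C)=C/C[C@H]1C[C@]2(CC=C(C)C)C(=O)[C@@](CC=C(C)C)(C(OC)=CC2=O)C1(C)C | intermediate
22 | 3-bromophenol | Oc1cccc(Br)c1 | starting material
23 | (3-bromophenoxy)(tert-butyl)dimethylsilane | CC(C)(C)[Si](C)(C)Oc1cccc(Br)c1 | intermediate
24 | {3-[(tert-butyldimethylsilyl)oxy]phenyl}lithium (not isolated) | [Li]c1cccc(O[Si](C)(C)C(C)(C)C)c1 | intermediate
25 | lithium 3-[(tert-butyldimethylsilyl)oxy]benzoate (not isolated) | [Li+].[O-]C(=O)c1cccc(O[Si](C)(C)C(C)(C)C)c1 | intermediate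
26 | 3-[(tert-butyldimethylsilyl)oxy]benzoyl chloride | ClC(=O)c1cccc(O[Si](C)(C)C(C)(C)C)c1 | intermediate
27 | 3-lithio derivative of 21 (not isolated) | CC(C)=CCC/C(C)=C/C[C@H]1C[C@]2(CC=C(C)C)C(=O)[C@@](CC=C(C)C)(C(OC)=C([Li])C2=O)C1(C)C | intermediate
28 | (1R,5R,7S)-3-{3-[(tert-butyldimethylsilyl)oxy]benzoyl}-7-[(2E)-3,7-dimethylocta-2,6-dienyl]-2-methoxy-8,8-dimethyl-1,5-bis(3-methylbut-2-enyl)bicyclo[3.3.1]non-2-ene-4,9-dione | CC(C)=CCC/C(C)=C/C[C@H]1C[C@]2(CC=C(C)C)C(=O)[C@@](CC=C(C)C)(C(OC)=C(C(=O)c3cccc(O[Si](C)(C)C(C)(C)C)c3)C2=O)C1(C)C | intermediate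
29 | (1S,5S,7S)-7-[(2E)-3,7-dimethylocta-2,6-dienyl]-4-hydroxy-3-(3-hydroxybenzoyl)-8,8-dimethyl-1,5-bis(3-methylbut-2-enyl)bicyclo[3.3.1]non-3-ene-2,9-dione | CC(C)=CCC/C(C)=C/C[C@H]1C[C@]2(CC=C(C)C)C(=O)[C@@](CC=C(C)C)(C(=O)C(C(=O)c3cccc(O)c3)=C2O)C1(C)C | target

**Step count**
Total steps: 14.
Longest linear sequence: 9 steps (1, 2, 3, 6, 7, 8, 10, 13, 14).

**Three steps most likely to fail**

1. **Step 8 (the proposed new step).**
   - The aldol has to close on a ketone flanked by two quaternary carbons.
   - The tertiary C1–H has to be exchanged.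
   - Epoxide formation or methoxide capture could compete with the shift.
   - Fallback (known chemistry; sets out from 10, comes back at 17): leave the C1 prenyl group out of the acyl chain, so that the shift ends at a CH2 carbon, the case in which this iodine(III) ring expansion is established, and prenylate C1 afterwards at the bridgehead. Purchased (2E)-3-methoxybut-2-enoic acid F1 is turned into (2E)-3-methoxybut-2-enoyl chloride F2 and used to acylate 10 under the conditions of step 6, giving the methyl-terminated diketone F3. Prenylation with 13 as in step 7 gives the (5S)-quaternary diketone F4. LDA (1.1 equiv, THF, −78 → 0 °C) closes the isolable cis-hydrindane aldol F5, and PhI(OAc)2/KOH/MeOH at 0 °C expands it to the C1–H bicyclic vinylogous ester F6. Because the vinylic C3–H is lithiated before the hindered C1–H, C3 is first blocked (LiTMP, TMSCl) as the 3-trimethylsilyl derivative F7. LDA and then I2 give the bridgehead iodide F8. Keck radical allylation (allyltributylstannane, Et3B, air) gives the 1-allyl compound F9. Cross-metathesis with 2-methylbut-2-ene (Grubbs II) gives the 1-prenyl-3-silyl compound F10, and TBAF removes the silyl group to give 17.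

2. **Step 7.**
   - The phase-transfer method is extrapolated from β-keto esters and α-acyl lactones to a 2-(β-methoxyenoyl)cyclopentanone, so the ee is uncertain.
   - O-alkylation or pyranone closure of 12 may intervene.
   - Fallback (sets out from 12, comes back at 14): run the alkylation of 12 with 13 without a chiral catalyst (K2CO3, acetone, rt) to the racemic quaternary diketone F11. Separate the enantiomers by preparative SFC on a chiral stationary phase. The (5S)-enantiomer is 14, and the (5R)-enantiomer F12 is set aside.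

3. **Step 10.**
   - The methylidene group is neopentyl-like, so hydroboration may be slow enough for carbonyl reduction or prenyl hydroboration to compete.
   - Exo/endo selectivity may be incomplete.
   - The hindered B-alkyl group may transmetallate poorly.
   - Fallback (sets out from 17, comes back at 21): hydroborate 17 to 20 as before, but oxidise (NaBO3·4H2O) to the endo-hydroxymethyl compound F13. At this stage any C7 epimer or over-reduced material is removed by chromatography. Appel iodination (I2, PPh3, imidazole) gives the primary iodide F14. Zinc insertion (Zn, LiCl, THF; ketone-tolerant) gives the alkylzinc iodide F15, and Negishi coupling with 19 (PdCl2(dppf)) gives 21.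

**Further compounds**
F1 | step 8 | (2E)-3-methoxybut-2-enoic acid (bought) | CO/C(C)=C/C(=O)O
F2 | step 8 | (2E)-3-methoxybut-2-enoyl chloride | CO/C(C)=C/C(Cl)=O
F3 | step 8 | 5-[(2E)-3-methoxybut-2-enoyl]-2,2-dimethyl-3-methylidenecyclopentan-1-one | C=C1CC(C(=O)/C=C(\C)OC)C(=O)C1(C)C
F4 | step 8 | (5S)-5-[(2E)-3-methoxybut-2-enoyl]-2,2-dimethyl-3-methylidene-5-(3-methylbut-2-enyl)cyclopentan-1-one | C=C1C[C@@](CC=C(C)C)(C(=O)/C=C(\C)OC)C(=O)C1(C)C
F5 | step 8 | (3aR,7aR)-7a-hydroxy-6-methoxy-1,1-dimethyl-2-methylidene-3a-(3-methylbut-2-enyl)-1,2,3,3a,7,7a-hexahydro-4H-inden-4-one | C=C1C[C@@]2(CC=C(C)C)C(=O)C=C(OC)C[C@@]2(O)C1(C)C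
F6 | step 8 | (1R,5S)-2-methoxy-8,8-dimethyl-7-methylidene-5-(3-methylbut-2-enyl)bicyclo[3.3.1]non-2-ene-4,9-dione | C=C1C[C@]2(CC=C(C)C)C(=O)[C@@H](C(OC)=CC2=O)C1(C)C
F7 | step 8 | 3-trimethylsilyl derivative of F6 | C=C1C[C@]2(CC=C(C)C)C(=O)[C@@H](C(OC)=C([Si](C)(C)C)C2=O)C1(C)C
F8 | step 8 | 1-iodo-3-trimethylsilyl derivative of F6 | C=C1C[C@]2(CC=C(C)C)C(=O)[C@@](I)(C(OC)=C([Si](C)(C)C)C2=O)C1(C)C
F9 | step 8 | 1-allyl-3-trimethylsilyl derivative of F6 | C=C1C[C@]2(CC=C(C)C)C(=O)[C@@](CC=C)(C(OC)=C([Si](C)(C)C)C2=O)C1(C)C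
F10 | step 8 | 3-trimethylsilyl derivative of 17 | C=C1C[C@]2(CC=C(C)C)C(=O)[C@@](CC=C(C)C)(C(OC)=C([Si](C)(C)C)C2=O)C1(C)C
F11 | step 7 | racemic 14 | C=C1CC(CC=C(C)C)(C(=O)/C=C(\CCC=C(C)C)OC)C(=O)C1(C)C
F12 | step 7 | (5R)-enantiomer of 14 | C=C1C[C@](CC=C(C)C)(C(=O)/C=C(\CCC=C(C)C)OC)C(=O)C1(C)C
F13 | step 10 | (1R,5S,7S)-7-(hydroxymethyl)-2-methoxy-8,8-dimethyl-1,5-bis(3-methylbut-2-enyl)bicyclo[3.3.1]non-2-ene-4,9-dione | OC[C@H]1C[C@]2(CC=C(C)C)C(=O)[C@@](CC=C(C)C)(C(OC)=CC2=O)C1(C)C
F14 | step 10 | 7-(iodomethyl) analogue of F13 | IC[C@H]1C[C@]2(CC=C(C)C)C(=O)[C@@](CC=C(C)C)(C(OC)=CC2=O)C1(C)C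
F15 | step 10 | alkylzinc iodide from F14 | I[Zn]C[C@H]1C[C@]2(CC=C(C)C)C(=O)[C@@](CC=C(C)C)(C(OC)=CC2=O)C1(C)C
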